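The flask has the north run's L but less G, 1.50 equiv against 2.1 equiv, and a shorter time, 2.0 min against 2.50 min. I want its L first.

| flask | L | G | remark | time |
|---|---|---|---|---|
| north | 0.61 M | 2.1 equiv | run made earlier |  |
| west | 0.61 M | 3.3 equiv | run made earlier |  |
| south | 0.92 M | 1.5 equiv | run made earlier |  |
| flask | 0.61 M | 1.50 equiv |  | 2.0 min |

| run | time / min | L / % | X / % |
|---|---|---|---|
| north | 0.333 | 92.1 | 6.1 |
| north | 0.833 | 82.4 | 11.2 |
| north | 1.50 | 69.7 | 15.3 |
| north | 2.50 | 59.3 | 18.8 |
| west | 0.667 | 77.1 | 13.9 |
| west | 1.33 | 63.8 | 17.8 |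
| west | 2.00 | 50.0 | 18.0 |
| west | 2.50 | 43.2 | 17.8 |
| south | 0.667 | 83.5 | 10.7 |
| south | 1.33 | 73.3 | 16.3 |
| south | 2.00 | 65.0 | 17.3 |
| south | 2.50 | 60.1 | 18.2 |

(standard deviation of a reading: 1 percentage point)

- amount of L at 2.0 min, in percent of the L charged
- amount of X at 2.0 min, in percent of the L charged
- amount of J at 2.0 min, in percent of the L charged
- amount of Q at 2.0 min, in percent of the L charged

I work in logarithms. Every listed route consumes L by L + G, so the log-loss of L, ln(charged over left), grows with G and with time. Scaling north's last reading of L by those two ratios, with G held at its charge as in a pseudo-first-order reckoning, gives the dose, the log-loss this flask would take at north's pace: 0.299. The real log-loss is the dose times the flask's mean share of G over north's.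

Each L lost costs one G as a mono adduct and two as Q, and I take each mean as the midpoint of G's ends. North's mean share is at most 0.903, and at least 0.851 because its X reading has not gone on to Q. The dose gives a notional loss of 25.8 % of the flask's L, reckoned with G held at its charge, and I use that loss to put the flask's mean share between 0.828 and 0.914. Hence I put L below 76.1 % and above 72.6 %, within the scatter of the reading.

The forecast gives L 74 %, inside my bracket, X 14.3 %, J 5 % and Q 6.7 %, and says “the J/Q split is uncertain”.

The flask gives L 73.3 %, X 14.4 %, J 6.49 % and Q 5.78 %.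

    G + J → Q (k = 1.60 × 10⁻⁴ M⁻¹ s⁻¹)
    L + G → J (k = 7.80 × 10⁻⁴ M⁻¹ s⁻¹)
    G + X → Q (k = 0.00690 M⁻¹ s⁻¹)
    L + G → X (k = 0.00240 M⁻¹ s⁻¹)

So L lies inside the bracket, and with G at 78 % of its own charge the midpoint share is 0.890, inside my range too. At 2.00 min this flask still makes X 1.77 times faster than it uses it. Left until 5.0 min, the same flask has a dose of 0.747, a notional loss of 52.6 % of its L with G held at its charge, which I use to reckon the G spent. The same reckoning then puts L between 48.5 % and 58.5 %, and that flask holds L 51.9 %.

The readings are calculated for substances that don't exist, and the scatter is random.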